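The catalyst Rh2(TCPTTL)4 (dirhodium tetrakis[N-tetrachlorophthaloyl-tert-leucinate]) is used as the enantiomer that delivers the (2S,3S) series; the sense of induction must be checked on the first run.

Ring A is the 4-hydroxy-2-pyranone on C3; ring B is the pyranone fused to the dihydrofuran. Locants C2, C3, C3a follow furo[3,2-c]pyran numbering. The target is the trans-(2S,3S) compound.

## Retrosynthetic overview

- Last step: fluoride removes four silyl groups from the fully assembled skeleton.
- Key disconnection: the dihydrofuran is cut at C3a–C3 and O1–C2. This gives a 3-diazopyran-2,4-dione (ring B, with C3 made electrophilic as a rhodium carbene, an α-cation equivalent of the 4-hydroxypyranone) and the styryl alkene of silyl-protected hispidin (ring A already attached). One chiral dirhodium-catalysed formal [3+2] step makes the C–C bond, the C–O bond and both stereocentres.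
- Each styrylpyranone comes from a dianion of triacetic acid lactone and a silylated hydroxybenzaldehyde (aldol addition, then dehydration).
- Ring order: pyranone rings A and B are bought ready-made as triacetic acid lactone; the dihydrofuran is the only ring formed, last, in the key step.

## Route

Step 1
Reactants: 1 3,4-dihydroxybenzaldehyde
Product: 2 3,4-bis[(tert-butyldimethylsilyl)oxy]benzaldehyde
Conditions: TBSCl (2.3 equiv), imidazole (3 equiv), DMF, 0 °C → rt
Reagents that add atoms: tert-butyldimethylsilyl chloride (TBSCl), CC(C)(C)[Si](C)(C)Cl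
Why: Imidazole-promoted silyl ether formation masks both phenols, which would otherwise quench the dianion of step 2 and insert into the carbene of step 7, while keeping the arene electron-rich.

Step 2
Reactants: 3 4-hydroxy-6-methyl-2H-pyran-2-one (triacetic acid lactone); 2 3,4-bis[(tert-butyldimethylsilyl)oxy]benzaldehyde
Product: 6 6-[(E)-2-{3,4-bis[(tert-butyldimethylsilyl)oxy]phenyl}ethenyl]-4-hydroxy-2H-pyran-2-one, via dilithium dianion of triacetic acid lactone 4 (not isolated), via racemic benzylic alcohol 5 (not isolated)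
Conditions: 3 (1.1 equiv), LiN(i-Pr)2 (2.2 equiv, commercial solution), THF, −78 → −40 °C; 2 (1.0 equiv), −78 → 0 °C; then TsOH·H2O (5 equiv), PhMe, 60 °C, same flask
Reagents that add atoms: none
Why: The second deprotonation occurs at the 6-methyl group, this carbanion adds to the non-enolisable aldehyde (vinylogous aldol addition of a dianion), and acid-catalysed E1 dehydration through the para-silyloxybenzyl cation gives the conjugated E-alkene as the thermodynamic isomer, leaving no stereocentre.

Step 3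
Reactants: 6 6-[(E)-2-{3,4-bis[(tert-butyldimethylsilyl)oxy]phenyl}ethenyl]-4-hydroxy-2H-pyran-2-one
Product: 7 6-[(E)-2-{3,4-bis[(tert-butyldimethylsilyl)oxy]phenyl}ethenyl]-4-[(triisopropylsilyl)oxy]-2H-pyran-2-one
Conditions: TIPSCl (1.2 equiv), imidazole (2 equiv), CH2Cl2, 0 °C → rt; filtration through Et3N-washed silica
Reagents that add atoms: triisopropylsilyl chloride (TIPSCl), CC(C)[Si](Cl)(C(C)C)C(C)C
Why: O-silylation of the acidic enol (pKa about 5) removes the O–H that would undergo carbene insertion in step 7, and the bulky triisopropylsilyl group gives a vinylogous silyl ester that tolerates handling and screens C3 and C5 of ring A.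

Step 4
Reactants: 8 4-hydroxybenzaldehyde
Product: 9 4-[(tert-butyldimethylsilyl)oxy]benzaldehyde
Conditions: TBSCl (1.2 equiv), imidazole (2 equiv), DMF, rt
Reagents that add atoms: tert-butyldimethylsilyl chloride (TBSCl), CC(C)(C)[Si](C)(C)Cl
Why: The same imidazole-promoted silyl ether formation as in step 1 protects the phenol for the dianion and carbene steps.

Step 5
Reactants: 3 4-hydroxy-6-methyl-2H-pyran-2-one (triacetic acid lactone); 9 4-[(tert-butyldimethylsilyl)oxy]benzaldehyde
Product: 13 6-[(E)-2-{4-[(tert-butyldimethylsilyl)oxy]phenyl}ethenyl]-4-hydroxy-2H-pyran-2-one, via sodium salt of triacetic acid lactone 10 (not isolated), via lithium sodium dianion of triacetic acid lactone 11 (not isolated), via racemic benzylic alcohol 12 (not isolated)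
Conditions: 3 (1.15 equiv), NaH (1.15 equiv), THF/DMPU (10:1), 0 °C → rt until H2 evolution ends; n-BuLi (1.10 equiv), −78 → −40 °C; 9 (1.0 equiv), −78 → 0 °C; then TsOH·H2O (3 equiv), PhMe, 60 °C, same flask
Reagents that add atoms: none
Why: Sodium hydride first gives the sodium enolate with loss of H2, n-butyllithium then removes a proton from the 6-methyl group of this deactivated vinylogous carboxylate as in the Huckin–Weiler generation of β-dicarbonyl dianions, the carbanion adds to the non-enolisable aldehyde (vinylogous aldol addition), and acid-catalysed E1 dehydration through the para-silyloxybenzyl cation gives the E-styrylpyranone without an amine in the flask.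

Step 6
Reactants: 13 6-[(E)-2-{4-[(tert-butyldimethylsilyl)oxy]phenyl}ethenyl]-4-hydroxy-2H-pyran-2-one
Product: 14 6-[(E)-2-{4-[(tert-butyldimethylsilyl)oxy]phenyl}ethenyl]-3-diazo-2H-pyran-2,4(3H)-dione
Conditions: p-ABSA (1.2 equiv), Et3N (1.5 equiv), MeCN, 0 °C → rt
Reagents that add atoms: 4-acetamidobenzenesulfonyl azide (p-ABSA), CC(=O)Nc1ccc(cc1)S(=O)(=O)N=[N+]=[N-]
Why: Regitz diazo transfer: the triethylammonium enolate of the cyclic 1,3-dicarbonyl attacks the terminal azide nitrogen at C3 and the adduct collapses to the 2-diazo-1,3-dicarbonyl and the sulfonamide, leaving the aryl silyl ether and the alkene untouched.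

Step 7
Reactants: 14 6-[(E)-2-{4-[(tert-butyldimethylsilyl)oxy]phenyl}ethenyl]-3-diazo-2H-pyran-2,4(3H)-dione; 7 6-[(E)-2-{3,4-bis[(tert-butyldimethylsilyl)oxy]phenyl}ethenyl]-4-[(triisopropylsilyl)oxy]-2H-pyran-2-one
Product: 15 (2S,3S)-2-{3,4-bis[(tert-butyldimethylsilyl)oxy]phenyl}-6-[(E)-2-{4-[(tert-butyldimethylsilyl)oxy]phenyl}ethenyl]-3-{2-oxo-4-[(triisopropylsilyl)oxy]-2H-pyran-6-yl}-2,3-dihydro-4H-furo[3,2-c]pyran-4-one
Conditions: Rh2(TCPTTL)4 (2 mol %, as the single enantiomer that gives 2S,3S), 7 (2.5 equiv, excess recovered), PhCF3, 4 Å MS, 40 °C, 14 added over 8 h by syringe pump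
Reagents that add atoms: none
Why: Proposed new method: loss of N2 from 14 on the divalent-rhodium dimer gives a rhodium-bound carbene in which C3 of the pyrandione, normally the nucleophilic carbon of the 1,3-dicarbonyl, is an electrophilic α-cation (enolonium) equivalent; the styryl alkene of 7, nucleophilic at the carbon next to ring A because attack there leaves a para-silyloxybenzyl cation, bonds to it inside the chiral pocket of the carboxylate ligands (this face selection sets C3), and the ketone oxygen then closes on the benzylic cation anti to the ring-A substituent (sets C2 trans), a formal [3+2] cycloaddition whose closest known relatives are the Rh2(OAc)4-catalysed dihydrofuran annulations of 3-diazo-4-oxocoumarins and 3-diazopyran-2,4-diones with styrenes and enol ethers, and the enantioselective cyclopropanations of acceptor-substituted diazo compounds with phthaloyl-tert-leucinate dirhodium catalysts.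

Step 8
Reactants: 15 (2S,3S)-2-{3,4-bis[(tert-butyldimethylsilyl)oxy]phenyl}-6-[(E)-2-{4-[(tert-butyldimethylsilyl)oxy]phenyl}ethenyl]-3-{2-oxo-4-[(triisopropylsilyl)oxy]-2H-pyran-6-yl}-2,3-dihydro-4H-furo[3,2-c]pyran-4-one
Product: 16 (2S,3S)-2-(3,4-dihydroxyphenyl)-3-(4-hydroxy-2-oxo-2H-pyran-6-yl)-6-[(E)-2-(4-hydroxyphenyl)ethenyl]-2,3-dihydro-4H-furo[3,2-c]pyran-4-one
Conditions: Bu4NF (6 equiv), AcOH (6 equiv), THF, 0 °C → rt, argon; Sephadex LH-20 or reverse-phase purification
Reagents that add atoms: none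
Why: Fluoride-driven desilylation cleaves all four Si–O bonds while acetic acid keeps the phenols and the pyranone enol protonated, so no phenoxide can open the benzylic C2–O bond and neither stereocentre is touched.

## Compound list

1 | 3,4-dihydroxybenzaldehyde | O=Cc1ccc(O)c(O)c1 | starting material
2 | 3,4-bis[(tert-butyldimethylsilyl)oxy]benzaldehyde | O=Cc1ccc(O[Si](C)(C)C(C)(C)C)c(O[Si](C)(C)C(C)(C)C)c1 | intermediate
3 | 4-hydroxy-6-methyl-2H-pyran-2-one (triacetic acid lactone) | Cc1cc(O)cc(=O)o1 | starting material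
4 | dilithium dianion of 4-hydroxy-6-methyl-2H-pyran-2-one, Li2(C6H4O3) (O4 oxide and 6-CH2 carbanion) | [Li+].[Li+].[CH2-]C1=CC([O-])=CC(=O)O1 | intermediate (not isolated)
5 | 6-{2-[3,4-bis((tert-butyldimethylsilyl)oxy)phenyl]-2-hydroxyethyl}-4-hydroxy-2H-pyran-2-one (racemic) | O=c1cc(O)cc(CC(O)c2ccc(O[Si](C)(C)C(C)(C)C)c(O[Si](C)(C)C(C)(C)C)c2)o1 | intermediate (not isolated)
6 | 6-[(E)-2-{3,4-bis[(tert-butyldimethylsilyl)oxy]phenyl}ethenyl]-4-hydroxy-2H-pyran-2-one | O=c1cc(O)cc(/C=C/c2ccc(O[Si](C)(C)C(C)(C)C)c(O[Si](C)(C)C(C)(C)C)c2)o1 | intermediate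
7 | 6-[(E)-2-{3,4-bis[(tert-butyldimethylsilyl)oxy]phenyl}ethenyl]-4-[(triisopropylsilyl)oxy]-2H-pyran-2-one | O=c1cc(O[Si](C(C)C)(C(C)C)C(C)C)cc(/C=C/c2ccc(O[Si](C)(C)C(C)(C)C)c(O[Si](C)(C)C(C)(C)C)c2)o1 | intermediate
8 | 4-hydroxybenzaldehyde | O=Cc1ccc(O)cc1 | starting material
9 | 4-[(tert-butyldimethylsilyl)oxy]benzaldehyde | O=Cc1ccc(O[Si](C)(C)C(C)(C)C)cc1 | intermediate
10 | sodium 6-methyl-2-oxo-2H-pyran-4-olate, Na(C6H5O3) | [Na+].Cc1cc([O-])cc(=O)o1 | intermediate (not isolated)
11 | lithium sodium dianion of 4-hydroxy-6-methyl-2H-pyran-2-one, LiNa(C6H4O3) (O4 oxide and 6-CH2 carbanion) | [Li+].[Na+].[CH2-]C1=CC([O-])=CC(=O)O1 | intermediate (not isolated)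
12 | 6-{2-[4-((tert-butyldimethylsilyl)oxy)phenyl]-2-hydroxyethyl}-4-hydroxy-2H-pyran-2-one (racemic) | O=c1cc(O)cc(CC(O)c2ccc(O[Si](C)(C)C(C)(C)C)cc2)o1 | intermediate (not isolated)
13 | 6-[(E)-2-{4-[(tert-butyldimethylsilyl)oxy]phenyl}ethenyl]-4-hydroxy-2H-pyran-2-one | O=c1cc(O)cc(/C=C/c2ccc(O[Si](C)(C)C(C)(C)C)cc2)o1 | intermediate
14 | 6-[(E)-2-{4-[(tert-butyldimethylsilyl)oxy]phenyl}ethenyl]-3-diazo-2H-pyran-2,4(3H)-dione | [N-]=[N+]=C1C(=O)C=C(/C=C/c2ccc(O[Si](C)(C)C(C)(C)C)cc2)OC1=O | intermediate
15 | (2S,3S)-2-{3,4-bis[(tert-butyldimethylsilyl)oxy]phenyl}-6-[(E)-2-{4-[(tert-butyldimethylsilyl)oxy]phenyl}ethenyl]-3-{2-oxo-4-[(triisopropylsilyl)oxy]-2H-pyran-6-yl}-2,3-dihydro-4H-furo[3,2-c]pyran-4-one | O=c1cc(O[Si](C(C)C)(C(C)C)C(C)C)cc([C@H]2c3c(cc(/C=C/c4ccc(O[Si](C)(C)C(C)(C)C)cc4)oc3=O)O[C@@H]2c2ccc(O[Si](C)(C)C(C)(C)C)c(O[Si](C)(C)C(C)(C)C)c2)o1 | intermediate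
16 | (2S,3S)-2-(3,4-dihydroxyphenyl)-3-(4-hydroxy-2-oxo-2H-pyran-6-yl)-6-[(E)-2-(4-hydroxyphenyl)ethenyl]-2,3-dihydro-4H-furo[3,2-c]pyran-4-one | O=c1cc(O)cc([C@H]2c3c(cc(/C=C/c4ccc(O)cc4)oc3=O)O[C@@H]2c2ccc(O)c(O)c2)o1 | target

## Step count and risks

Total steps: 8. Longest linear sequence: 5 (steps 1, 2, 3, 7, 8; the branch through steps 4, 5, 6, 7, 8 is equally long).

The three steps most likely to fail:

**Step 7 (key step).** The alkene of 7 is deactivated by ring A and may react slowly. The carbene can also attack the styryl alkene of 14 or of 15; slow addition and excess 7 are meant to limit this. Closure through the lactone oxygen would give the furo[2,3-b]pyran-4-one isomer. The level and sense of enantioselectivity are untested. The fallback sets out from 13 and 7 and replaces the carbene by a one-electron oxidative annulation followed by resolution. Ag2CO3 on Celite (2.5 equiv of monovalent silver) in MeCN at 80 °C oxidises the enol of 13 to the electrophilic C3 radical. This radical adds to the alkene of 7 at the carbon next to ring A, and oxidation of the benzylic radical and ring closure give the trans-dihydrofuran as a racemate, that is 15 together with its (2R,3R)-enantiomer F1. Preparative HPLC on a cellulose tris(3,5-dimethylphenylcarbamate) phase separates the two, and the route is rejoined at 15 before step 8.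

**Step 2 (step 5 is the analogous condensation and carries the same risk).** The one-flask acid dehydration passes through a benzylic cation that can alkylate C3 of another pyranone instead of eliminating, and the dianion is poorly soluble. The fallback sets out from 2 and avoids both the dianion and the cation. Horner–Wadsworth–Emmons olefination of 2 with diethyl [2-(methoxy(methyl)amino)-2-oxoethyl]phosphonate (NaH, THF, 0 °C) gives (E)-3-{3,4-bis[(tert-butyldimethylsilyl)oxy]phenyl}-N-methoxy-N-methylprop-2-enamide F2. C-acylation of 2,2,6-trimethyl-4H-1,3-dioxin-4-one at its 6-methyl group by this amide (LiN(SiMe3)2, 2.2 equiv, THF, −78 °C) gives the β-keto dioxinone 6-[(E)-4-{3,4-bis[(tert-butyldimethylsilyl)oxy]phenyl}-2-oxobut-3-en-1-yl]-2,2-dimethyl-4H-1,3-dioxin-4-one F3. Heating this dioxinone in toluene at 110 °C expels acetone and closes the 4-hydroxy-2-pyranone with the E-alkene already in place, rejoining the route at 6.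

**Step 3.** The vinylogous silyl ester 7 may hydrolyse on purification or during recovery of the excess used in step 7, and some silylation at the lactone oxygen is possible. The fallback sets out from 6 and uses an acetal instead of a silyl group on ring A. 2-(Trimethylsilyl)ethoxymethyl chloride with i-Pr2NEt in CH2Cl2 at 0 °C gives 6-[(E)-2-{3,4-bis[(tert-butyldimethylsilyl)oxy]phenyl}ethenyl]-4-{[2-(trimethylsilyl)ethoxy]methoxy}-2H-pyran-2-one F4, which is stable on silica. This acetal takes the place of 7 in step 7 and gives the corresponding (2S,3S)-cycloadduct F5. Under the step 8 conditions fluoride removes the three aryl silyl groups and the acetal ester of the acidic pyranone enol in one operation, rejoining the route at 16.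

## Further compounds

F1 | step 7 | (2R,3R)-enantiomer of 15 | O=c1cc(O[Si](C(C)C)(C(C)C)C(C)C)cc([C@@H]2c3c(cc(/C=C/c4ccc(O[Si](C)(C)C(C)(C)C)cc4)oc3=O)O[C@H]2c2ccc(O[Si](C)(C)C(C)(C)C)c(O[Si](C)(C)C(C)(C)C)c2)o1
F2 | step 2 | (E)-3-{3,4-bis[(tert-butyldimethylsilyl)oxy]phenyl}-N-methoxy-N-methylprop-2-enamide | CON(C)C(=O)/C=C/c1ccc(O[Si](C)(C)C(C)(C)C)c(O[Si](C)(C)C(C)(C)C)c1
F3 | step 2 | 6-[(E)-4-{3,4-bis[(tert-butyldimethylsilyl)oxy]phenyl}-2-oxobut-3-en-1-yl]-2,2-dimethyl-4H-1,3-dioxin-4-one | CC1(C)OC(CC(=O)/C=C/c2ccc(O[Si](C)(C)C(C)(C)C)c(O[Si](C)(C)C(C)(C)C)c2)=CC(=O)O1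
F4 | step 3 | 6-[(E)-2-{3,4-bis[(tert-butyldimethylsilyl)oxy]phenyl}ethenyl]-4-{[2-(trimethylsilyl)ethoxy]methoxy}-2H-pyran-2-one | C[Si](C)(C)CCOCOc1cc(/C=C/c2ccc(O[Si](C)(C)C(C)(C)C)c(O[Si](C)(C)C(C)(C)C)c2)oc(=O)c1
F5 | step 3 | (2S,3S)-2-{3,4-bis[(tert-butyldimethylsilyl)oxy]phenyl}-6-[(E)-2-{4-[(tert-butyldimethylsilyl)oxy]phenyl}ethenyl]-3-(2-oxo-4-{[2-(trimethylsilyl)ethoxy]methoxy}-2H-pyran-6-yl)-2,3-dihydro-4H-furo[3,2-c]pyran-4-one | O=c1cc(OCOCC[Si](C)(C)C)cc([C@H]2c3c(cc(/C=C/c4ccc(O[Si](C)(C)C(C)(C)C)cc4)oc3=O)O[C@@H]2c2ccc(O[Si](C)(C)C(C)(C)C)c(O[Si](C)(C)C(C)(C)C)c2)o1
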